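## Retrosynthetic overview
1. The 1,2-dioxan-3-ol comes from a 1,2-dioxolan-3-ol by a one-carbon ring expansion. The ring CH2 undergoes a 1,2-shift onto a diazoethane-derived carbon, which makes C3–C4 and C4–C5 and sets C4. C3 follows by anomeric equilibration.
2. The dioxolanol comes from an (E)-β,β-dialkyl enone and H2O2. A catalyst-controlled conjugate perhydration builds the O–O ring and sets C6.
3. The enone comes from a Negishi coupling of the side-chain alkylzinc with the E-enol triflate of acetylacetone, with the alkene geometry retained.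
4. The side chain comes from a Z-selective Wittig reaction (benzaldehyde plus a six-carbon linker) and a Cu-catalysed Grignard coupling with (S)-3-bromo-2-methylpropan-1-ol, which supplies the side-chain stereocentre.
5. Ring order: the five-membered peroxide ring is made first and then expanded to the six-membered ring. No protecting groups are used.

Assumption: the target is (3S,4R,6S,2'R,9'Z) with ring numbering O1, O2, C3(OH) to C6. The hemiketal carbon C3 is configurationally labile, and the drawn 3S isomer (axial OH, with 4-Me and the side chain equatorial) is taken as the thermodynamic anomer.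

## Route

Step 1
Reactants: 1 1-bromo-6-chlorohexane
Product: 2 (6-chlorohexyl)triphenylphosphonium bromide
Conditions: PPh3 (1.0 equiv), MeCN, reflux, 24 h
Reagents that add atoms: triphenylphosphine, c1ccc(cc1)P(c1ccccc1)c1ccccc1
Why: SN2 quaternisation of the phosphine occurs only at C–Br because bromide is a far better leaving group than chloride.

Step 2
Reactants: 2 (6-chlorohexyl)triphenylphosphonium bromide; 3 benzaldehyde
Product: 5 [(1Z)-7-chlorohept-1-en-1-yl]benzene, via phosphonium ylide 4 (not isolated)
Conditions: NaHMDS, THF, −78 °C; then 3, −78 °C to rt; polish on AgNO3–silica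
Reagents that add atoms: none
Why: A lithium-free Wittig reaction of a non-stabilised ylide goes through the kinetic cis-oxaphosphetane and gives the Z-styrene (about 95:5), and the alkyl chloride is too slow to alkylate the ylide at −78 °C.

Step 3
Reactants: 5 [(1Z)-7-chlorohept-1-en-1-yl]benzene; 6 (2S)-3-bromo-2-methylpropan-1-ol
Product: 9 (2R,9Z)-2-methyl-10-phenyldec-9-en-1-ol, via alkenyl Grignard reagent 7 (not isolated), via bromo alkoxide 8 (not isolated)
Conditions: 5, Mg, THF, reflux; 6, MeMgCl, THF, −20 °C; combine, Li2CuCl4 (3 mol %), −20 °C to rt; aq NH4Cl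
Reagents that add atoms: none
Why: A copper-catalysed sp3–sp3 Grignard cross-coupling (Kochi type) displaces the primary bromide, and the chiral-pool stereocentre is not touched, so the descriptor changes from S to R only through CIP ranking.

Step 4
Reactants: 9 (2R,9Z)-2-methyl-10-phenyldec-9-en-1-ol
Product: 10 [(1Z,9R)-10-bromo-9-methyldec-1-en-1-yl]benzene
Conditions: CBr4, PPh3, CH2Cl2, 0 °C
Reagents that add atoms: carbon tetrabromide, BrC(Br)(Br)Br
Why: The Appel reaction converts the primary alcohol into the bromide under neutral conditions that leave the Z-styrene and the β-stereocentre alone.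

Step 5
Reactants: 11 pentane-2,4-dione
Product: 12 (2E)-4-oxopent-2-en-2-yl trifluoromethanesulfonate
Conditions: DBU, Tf2O, CH2Cl2, −78 to 0 °C
Reagents that add atoms: triflic anhydride, O=S(=O)(OS(=O)(=O)C(F)(F)F)C(F)(F)F
Why: O-triflation of the unchelated DBU enolate, which adopts the dipole-minimised W shape, gives the E-enol triflate with OTf trans to the acyl group.

Step 6
Reactants: 10 [(1Z,9R)-10-bromo-9-methyldec-1-en-1-yl]benzene; 12 (2E)-4-oxopent-2-en-2-yl trifluoromethanesulfonate
Product: 14 (3E,6R,13Z)-4,6-dimethyl-14-phenyltetradeca-3,13-dien-2-one, via alkylzinc bromide 13 (not isolated)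
Conditions: Zn, I2 (5 mol %), DMA, 80 °C; then 12, PdCl2(dppf) (3 mol %), THF, rt
Reagents that add atoms: none
Why: In this Negishi coupling, zerovalent palladium adds oxidatively to the C–OTf bond with retention of geometry, the wide-bite-angle ligand suppresses β-hydride loss, and the organozinc tolerates the methyl ketone.

Step 7
Reactants: 14 (3E,6R,13Z)-4,6-dimethyl-14-phenyltetradeca-3,13-dien-2-one
Product: 16 (5S)-3,5-dimethyl-5-[(2R,9Z)-2-methyl-10-phenyldec-9-en-1-yl]-1,2-dioxolan-3-ol, via open-chain hydroperoxy ketone 15 (not isolated)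
Conditions: 9-amino-9-deoxy-epi-quinidine (10 mol %), Cl3CCO2H (20 mol %), 50% aq H2O2 (3 equiv), dioxane, 30 °C
Reagents that add atoms: hydrogen peroxide, OO
Why: Proposed new method: primary-amine iminium activation, with the protonated quinuclidine steering H2O2 (a Weitz–Scheffer-type conjugate addition stopped at the peroxyhemiketal), is known for β-monosubstituted acyclic enones and, uncatalysed, for mesityl oxide, and is extended here to a β,β-dialkyl enone; attack on the Si face of C4 of the E-alkene sets the tertiary C–OO centre as S (the quinine-derived pseudoenantiomer would give the epimer), and closure of 15 onto the ketone blocks epoxide formation; closest known reaction type: cinchona-amine-catalysed asymmetric hydroperoxidation of enones.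

Step 8
Reactants: 16 (5S)-3,5-dimethyl-5-[(2R,9Z)-2-methyl-10-phenyldec-9-en-1-yl]-1,2-dioxolan-3-ol; 17 N-ethyl-N-nitrosourea
Product: 19 (3S,4R,6S)-3,4,6-trimethyl-6-[(2R,9Z)-2-methyl-10-phenyldec-9-en-1-yl]-1,2-dioxan-3-ol, via diazoethane 18 (not isolated)
Conditions: 17, aq KOH/toluene, 0 °C, organic layer dried over KOH; slow addition to 16, Sc(OTf)3 (10 mol %), Ph-pybox (12 mol %, the enantiomer that delivers the 4R configuration), toluene/CH2Cl2, −78 to −40 °C; aq NaHCO3
Reagents that add atoms: none
Why: Proposed new method: trivalent scandium ionises the peroxyhemiketal to the five-membered peroxycarbenium ion (the species Lewis acids generate from 3-alkoxy-1,2-dioxolanes for allylsilane capture), diazoethane adds through carbon, and the ring CH2 antiperiplanar to N2+ undergoes a 1,2-shift with loss of N2 (Tiffeneau–Demjanov type), favoured because it relieves dioxolane strain and regenerates an O-stabilised cation that the scandium-bound hydroxide recaptures; the pybox pocket decides which prochiral face of diazoethane bonds and the shift inverts that carbon to give 4R (the ligand antipode would give the 4-epimer), C6 is untouched, and C3 equilibrates to the axial-OH 3S hemiketal; closest known reaction type: Sc(OTf)3/chiral oxazoline-catalysed enantioselective diazoalkane ring expansion of cycloalkanones.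

## Compound list
1 | 1-bromo-6-chlorohexane | ClCCCCCCBr | starting material
2 | (6-chlorohexyl)triphenylphosphonium bromide | ClCCCCCC[P+](c1ccccc1)(c1ccccc1)c1ccccc1.[Br-] | intermediate
3 | benzaldehyde | O=Cc1ccccc1 | starting material
4 | (6-chlorohexylidene)triphenylphosphorane | ClCCCCCC=P(c1ccccc1)(c1ccccc1)c1ccccc1 | intermediate
5 | [(1Z)-7-chlorohept-1-en-1-yl]benzene | ClCCCCC/C=C\c1ccccc1 | intermediate
6 | (2S)-3-bromo-2-methylpropan-1-ol | C[C@H](CBr)CO | starting material
7 | [(6Z)-7-phenylhept-6-en-1-yl]magnesium chloride | Cl[Mg]CCCCC/C=C\c1ccccc1 | intermediate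
8 | chloromagnesium (2S)-3-bromo-2-methylpropan-1-olate | C[C@H](CBr)CO[Mg]Cl | intermediate
9 | (2R,9Z)-2-methyl-10-phenyldec-9-en-1-ol | C[C@H](CCCCCC/C=C\c1ccccc1)CO | intermediate
10 | [(1Z,9R)-10-bromo-9-methyldec-1-en-1-yl]benzene | C[C@H](CCCCCC/C=C\c1ccccc1)CBr | intermediate
11 | pentane-2,4-dione | CC(=O)CC(C)=O | starting material
12 | (2E)-4-oxopent-2-en-2-yl trifluoromethanesulfonate | CC(=O)/C=C(\C)OS(=O)(=O)C(F)(F)F | intermediate
13 | [(2R,9Z)-2-methyl-10-phenyldec-9-en-1-yl]zinc bromide | C[C@H](CCCCCC/C=C\c1ccccc1)C[Zn]Br | intermediate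
14 | (3E,6R,13Z)-4,6-dimethyl-14-phenyltetradeca-3,13-dien-2-one | C[C@H](CCCCCC/C=C\c1ccccc1)C/C(C)=C/C(C)=O | intermediate
15 | (4S,6R,13Z)-4-hydroperoxy-4,6-dimethyl-14-phenyltetradec-13-en-2-one | C[C@H](CCCCCC/C=C\c1ccccc1)C[C@@](OO)(C)CC(C)=O | intermediate
16 | (5S)-3,5-dimethyl-5-[(2R,9Z)-2-methyl-10-phenyldec-9-en-1-yl]-1,2-dioxolan-3-ol (equilibrating C3 anomers) | C[C@H](CCCCCC/C=C\c1ccccc1)C[C@@]1(C)CC(C)(O)OO1 | intermediate
17 | N-ethyl-N-nitrosourea | CCN(N=O)C(N)=O | starting material
18 | diazoethane | CC=[N+]=[N-] | intermediate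
19 | (3S,4R,6S)-3,4,6-trimethyl-6-[(2R,9Z)-2-methyl-10-phenyldec-9-en-1-yl]-1,2-dioxan-3-ol | C[C@H](CCCCCC/C=C\c1ccccc1)C[C@@]1(C)C[C@@H](C)[C@@](C)(O)OO1 | target

## Totals
Total steps: 8. Longest linear sequence: 7 (steps 1, 2, 3, 4, 6, 7, 8).

## Steps most likely to fail

**Step 8 (new ring expansion).**
- Risks: ethylation of the O–H groups by diazoethane, migration of the C3 methyl instead of the ring CH2, and weak catalyst control at C4.
- The fallback uses known chemistry, sets out from 16 and comes back at 19.
- The ring-opened tautomer is capped with Et3SiOTf/2,6-lutidine (CH2Cl2, −78 °C) as the acyclic silyl peroxide (4S,6R,13Z)-4,6-dimethyl-14-phenyl-4-[(triethylsilyl)peroxy]tetradec-13-en-2-one F1.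
- The free methyl ketone then undergoes the classical ligand-free diazoalkane homologation with 18, made from 17 as before (Büchner–Curtius–Schlotterbeck reaction, Sc(OTf)3 5 mol %, toluene, −78 °C).
- This gives (3R,5S,7R,14Z)-3,5,7-trimethyl-15-phenyl-5-[(triethylsilyl)peroxy]pentadec-14-en-2-one F2 together with (3S,5S,7R,14Z)-3,5,7-trimethyl-15-phenyl-5-[(triethylsilyl)peroxy]pentadec-14-en-2-one F3.
- The two epimers are separated by HPLC, and F3 is re-equilibrated with DBU and recycled.
- HF·pyridine (THF, 0 °C) then frees (3R,5S,7R,14Z)-5-hydroperoxy-3,5,7-trimethyl-15-phenylpentadec-14-en-2-one F4, which closes spontaneously to 19.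

**Step 7 (new substrate class).**
- Risks: slow iminium formation, E/Z scrambling through the dienamine that erodes the C6 configuration, and leakage to the epoxide.
- The fallback sets out from 14 and comes back at 16, and it gives up catalyst control.
- Compound 14 is stirred with 30% H2O2 in MeOH held at pH 8 (NaHCO3 buffer, 0 °C). This is the perhydration long known for mesityl oxide.
- It gives about 1:1 of 16 and (5R)-3,5-dimethyl-5-[(2R,9Z)-2-methyl-10-phenyldec-9-en-1-yl]-1,2-dioxolan-3-ol F5.
- These are diastereomers because of the side-chain stereocentre, so they are separated by preparative HPLC.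

**Step 6 (Negishi coupling).**
- Risks: loss of E geometry, β-hydride elimination, and hydrolysis of the activated triflate.
- The fallback sets out from 10 and comes back at 14, and it builds the trisubstituted alkene by carbometalation instead of cross-coupling.
- Lithium acetylide–ethylenediamine (DMSO, rt) displaces the bromide to give (4R,11Z)-4-methyl-12-phenyldodec-11-en-1-yne F6.
- Zirconium-catalysed syn-methylalumination (Me3Al, Cp2ZrCl2 cat., CH2Cl2, rt) touches only the terminal alkyne and gives dimethyl[(1E,4R,11Z)-2,4-dimethyl-12-phenyldodeca-1,11-dien-1-yl]alane F7.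
- Acetyl chloride (0 °C) acylates F7 with retention of geometry to give 14.

## Further compounds
F1 | step 8 | (4S,6R,13Z)-4,6-dimethyl-14-phenyl-4-[(triethylsilyl)peroxy]tetradec-13-en-2-one | C[C@H](CCCCCC/C=C\c1ccccc1)C[C@@](OO[Si](CC)(CC)CC)(C)CC(C)=O
F2 | step 8 | (3R,5S,7R,14Z)-3,5,7-trimethyl-15-phenyl-5-[(triethylsilyl)peroxy]pentadec-14-en-2-one | C[C@H](CCCCCC/C=C\c1ccccc1)C[C@@](OO[Si](CC)(CC)CC)(C)C[C@@H](C)C(C)=O
F3 | step 8 | (3S,5S,7R,14Z)-3,5,7-trimethyl-15-phenyl-5-[(triethylsilyl)peroxy]pentadec-14-en-2-one | C[C@H](CCCCCC/C=C\c1ccccc1)C[C@@](OO[Si](CC)(CC)CC)(C)C[C@H](C)C(C)=O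
F4 | step 8 | (3R,5S,7R,14Z)-5-hydroperoxy-3,5,7-trimethyl-15-phenylpentadec-14-en-2-one | C[C@H](CCCCCC/C=C\c1ccccc1)C[C@@](OO)(C)C[C@@H](C)C(C)=O
F5 | step 7 | (5R)-3,5-dimethyl-5-[(2R,9Z)-2-methyl-10-phenyldec-9-en-1-yl]-1,2-dioxolan-3-ol | C[C@H](CCCCCC/C=C\c1ccccc1)C[C@]1(C)CC(C)(O)OO1
F6 | step 6 | (4R,11Z)-4-methyl-12-phenyldodec-11-en-1-yne | C[C@H](CCCCCC/C=C\c1ccccc1)CC#C
F7 | step 6 | dimethyl[(1E,4R,11Z)-2,4-dimethyl-12-phenyldodeca-1,11-dien-1-yl]alane | C[C@H](CCCCCC/C=C\c1ccccc1)C/C(C)=C/[Al](C)C
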